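**Retrosynthetic overview**
- The target is reached last by hydrogenolysis of the single 2'-O-benzyl ether of the 5,7-dihydroxyflavone 5'-acetate.
- Ring A is disconnected at C4a–C5 and C8–C8a: a [4+2] addition of 1-methoxy-1,3-bis(trimethylsilyloxy)buta-1,3-diene to the C5=C6 bond of a 2-aryl-3-methoxy-5-(p-tolylsulfinyl)-4-pyranone, then loss of sulfenic acid, methanol and silyl groups. The strategy rests on ring A carrying oxygen only at C5 and C7 (C6–H, C8–H) and being fused to the pyranone along C4a–C8a.
- Ring C (the pyranone) is closed by O1–C6 addition–elimination in a 1,3-diketone made from the B-ring aroyl chloride and the α'-enolate of a sulfinyl enaminone.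
- The B-ring acid comes from vanillin (MOM ether, Baeyer–Villiger, benzylation, bromination para to OMe, carboxylation); the enaminone from methyl p-tolyl sulfoxide, methyl methoxyacetate and DMF dimethyl acetal; the diene from methyl acetoacetate.
- Ring order: B (from vanillin), then C (pyranone), then A (cycloaddition–aromatisation).

Key step: step 13

Remark 1: the target has no stereocentre; the sulfoxide is used as the racemate, and enaminone geometry, keto–enol forms and diastereomers of intermediates are left unspecified because all are erased later.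
Remark 2: the activating group at pyranone C5 is p-tolylsulfinyl, not sulfonyl, because in the cis-fused cycloadduct the only β-hydrogen (C8a–H) is unactivated and syn to sulfur, so a sulfone has no low-energy elimination path whereas a sulfoxide leaves by thermal syn-elimination.

**Route**

Step 1
Reactants: 1 vanillin
Product: 2 3-methoxy-4-(methoxymethoxy)benzaldehyde
Conditions: MOMCl, i-Pr2NEt, CH2Cl2, 0 °C→rt
Reagents that add atoms: chloromethyl methyl ether, COCCl
Why: O-alkylation of the phenol (Williamson-type MOM ether formation) masks the future 5'-oxygen with a group that survives base, organolithium and enolate chemistry.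

Step 2
Reactants: 2 3-methoxy-4-(methoxymethoxy)benzaldehyde
Product: 4 3-methoxy-4-(methoxymethoxy)phenol, via aryl formate 3 (not isolated)
Conditions: mCPBA (1.3 equiv), CH2Cl2, 0 °C→rt; then K2CO3 (2 equiv), MeOH, rt
Reagents that add atoms: 3-chloroperoxybenzoic acid, O=C(OO)c1cccc(Cl)c1
Why: Baeyer–Villiger (Dakin-type) oxidation in which the electron-rich aryl group migrates to give the aryl formate, which is methanolysed in the same flask to the phenol that becomes the 2'-oxygen.

Step 3
Reactants: 4 3-methoxy-4-(methoxymethoxy)phenol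
Product: 5 4-(benzyloxy)-2-methoxy-1-(methoxymethoxy)benzene
Conditions: BnBr, K2CO3, DMF, rt
Reagents that add atoms: benzyl bromide, BrCc1ccccc1
Why: Williamson etherification installs the benzyl group that is removed only in the last step.

Step 4
Reactants: 5 4-(benzyloxy)-2-methoxy-1-(methoxymethoxy)benzene
Product: 6 1-(benzyloxy)-2-bromo-5-methoxy-4-(methoxymethoxy)benzene
Conditions: NBS (1.05 equiv), MeCN, 0 °C→rt
Reagents that add atoms: N-bromosuccinimide, O=C1CCC(=O)N1Br
Why: Electrophilic aromatic bromination of a 1,2,4-trialkoxybenzene should go to the position para to OMe and ortho to OBn, the most activated site that is not flanked by two substituents.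

Step 5
Reactants: 6 1-(benzyloxy)-2-bromo-5-methoxy-4-(methoxymethoxy)benzene
Product: 7 2-(benzyloxy)-4-methoxy-5-(methoxymethoxy)benzoic acid
Conditions: n-BuLi (1.05 equiv), THF, −78 °C; CO2 (g), −78→0 °C; 1 M HCl to pH 3, 0 °C
Reagents that add atoms: carbon dioxide, O=C=O
Why: Bromine–lithium exchange followed by carboxylation of the aryllithium, which at −78 °C should outrun benzylic deprotonation, places the future flavone C2 carbon on the B ring.

Step 6
Reactants: 8 methyl p-tolyl sulfoxide (racemic); 9 methyl methoxyacetate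
Product: 10 1-methoxy-3-(4-methylbenzenesulfinyl)propan-2-one
Conditions: 8 (1.1 equiv), LDA (2.2 equiv), THF, −78→−30 °C; 9 (1.0 equiv), −78→0 °C; aq NH4Cl
Reagents that add atoms: none
Why: Claisen-type acylation of the α-sulfinyl carbanion by the ester gives the β-keto sulfoxide, and the second equivalent of base holds the product as its enolate so that no second addition occurs.

Step 7
Reactants: 10 1-methoxy-3-(4-methylbenzenesulfinyl)propan-2-one
Product: 11 4-(dimethylamino)-1-methoxy-3-(4-methylbenzenesulfinyl)but-3-en-2-one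
Conditions: Me2NCH(OMe)2 (1.3 equiv), PhMe, 40 °C
Reagents that add atoms: N,N-dimethylformamide dimethyl acetal, COC(OC)N(C)C
Why: Condensation of the active methylene between C=O and S=O with the amide acetal gives the push–pull enaminone, adding the carbon that becomes C8a and blocking the sulfur-bearing carbon against later enolisation.

Step 8
Reactants: 7 2-(benzyloxy)-4-methoxy-5-(methoxymethoxy)benzoic acid; 11 4-(dimethylamino)-1-methoxy-3-(4-methylbenzenesulfinyl)but-3-en-2-one
Product: 13 1-[2-(benzyloxy)-4-methoxy-5-(methoxymethoxy)phenyl]-5-(dimethylamino)-2-methoxy-4-(4-methylbenzenesulfinyl)pent-4-ene-1,3-dione, via aroyl chloride 12 (not isolated)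
Conditions: 7, 1-chloro-N,N,2-trimethylprop-1-en-1-amine (1.1 equiv), CH2Cl2, 0 °C→rt, solvent exchanged to THF; 11 (2.0 equiv), LiHMDS (2.0 equiv), THF, −78 °C; add 12, −78→−40 °C; aq NH4Cl
Reagents that add atoms: none
Why: C-acylation of the α'-lithium enolate of a β-amino enone by an aroyl chloride (the first half of the standard γ-pyranone synthesis) should work because OCH2 is the only enolisable site of 11, and the neutral chloroenamine activation spares the MOM ether.

Step 9
Reactants: 13 1-[2-(benzyloxy)-4-methoxy-5-(methoxymethoxy)phenyl]-5-(dimethylamino)-2-methoxy-4-(4-methylbenzenesulfinyl)pent-4-ene-1,3-dione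
Product: 14 2-[2-(benzyloxy)-5-hydroxy-4-methoxyphenyl]-3-methoxy-5-(4-methylbenzenesulfinyl)-4H-pyran-4-one
Conditions: TsOH·H2O (2.5 equiv), MeOH–CH2Cl2 1:1, 40 °C; aq NaHCO3
Reagents that add atoms: none
Why: Acid-catalysed 6-endo oxa-Michael addition–elimination of the diketone enol oxygen onto the enaminone carbon expels dimethylamine and closes the 4-pyranone, while the same acid transacetalises the MOM ether to methanol; the acid has a non-nucleophilic counter-ion so the sulfoxide should not be reduced.

Step 10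
Reactants: 14 2-[2-(benzyloxy)-5-hydroxy-4-methoxyphenyl]-3-methoxy-5-(4-methylbenzenesulfinyl)-4H-pyran-4-one
Product: 15 4-(benzyloxy)-2-methoxy-5-[3-methoxy-5-(4-methylbenzenesulfinyl)-4-oxo-4H-pyran-2-yl]phenyl acetate
Conditions: Ac2O (1.5 equiv), pyridine (3 equiv), CH2Cl2, 0 °C→rt
Reagents that add atoms: acetic anhydride, CC(=O)OC(C)=O
Why: O-acetylation of the only free hydroxyl fixes the 5'-acetate before any A-ring hydroxyl exists, and at this temperature acetic anhydride should not start Pummerer chemistry at the vinyl sulfoxide.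

Step 11
Reactants: 16 methyl acetoacetate
Product: 17 methyl 3-(trimethylsilyloxy)but-2-enoate (E/Z mixture)
Conditions: TMSCl (1.2 equiv), Et3N (1.3 equiv), hexane, rt
Reagents that add atoms: chlorotrimethylsilane, C[Si](C)(C)Cl
Why: O-silylation of the β-keto ester enol gives the silyl enol ether.

Step 12
Reactants: 17 methyl 3-(trimethylsilyloxy)but-2-enoate
Product: 18 (1Z)-1-methoxy-1,3-bis(trimethylsilyloxy)buta-1,3-diene
Conditions: LDA (1.1 equiv), THF, −78 °C; TMSCl (1.2 equiv), −78 °C→rt; used crude or distilled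
Reagents that add atoms: chlorotrimethylsilane, C[Si](C)(C)Cl
Why: γ-Deprotonation of the vinylogous ester and O-silylation of the dienolate give the silyl ketene acetal diene, a standard preparation of this acetoacetate dianion equivalent.

Step 13
Reactants: 15 4-(benzyloxy)-2-methoxy-5-[3-methoxy-5-(4-methylbenzenesulfinyl)-4-oxo-4H-pyran-2-yl]phenyl acetate; 18 (1Z)-1-methoxy-1,3-bis(trimethylsilyloxy)buta-1,3-diene
Product: 21 4-(benzyloxy)-5-(5,7-dihydroxy-3-methoxy-4-oxo-4H-chromen-2-yl)-2-methoxyphenyl acetate, via cis-fused cycloadduct 19 (not isolated), via bis-silyl ether 20 (not isolated)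
Conditions: 18 (3 equiv), PhMe, 80 °C, sealed tube, no Lewis acid; then 0.5 M HCl, THF, 0 °C, short
Reagents that add atoms: none
Why: Proposed new method: the terminal CH2 of the diene, its most nucleophilic carbon, bonds to pyranone C6 (β to both the C4 carbonyl and the sulfinyl group) and the ketene-acetal carbon bonds to C5 in a thermal normal-demand Diels–Alder reaction, concerted but asynchronous, which closes ring A by intermolecular [4+2] cycloaddition across the C5=C6 bond. Suprafacial addition makes the ring fusion cis, so C8a–H and the C4a sulfinyl group are syn and p-toluenesulfenic acid should leave by thermal syn-elimination to give the C4a=C8a double bond; ionisation of the doubly vinylogous C5 ketal with loss of methanol and a C8 proton then gives the 5,7-bis(silyloxy) arene, which the acidic work-up desilylates. The closest known reactions are the Diels–Alder/sulfoxide-elimination aromatisations of 3-sulfinylchromones and 2-sulfinylquinones with oxygenated dienes, which have not been extended to a monocyclic 4-pyranone. No stereocentre remains, since the transient cis fusion serves only the elimination and the sulfur centre is lost. The step needs regioselectivity, which the polarisation of the push–pull C5=C6 bond (electrophilic C6) matched to the largest HOMO coefficient at the diene CH2 should secure, and site selectivity over the tetrasubstituted, unactivated C2=C3 bond. Neutral conditions are chosen to disfavour the Michael/retro-oxa-Michael opening of the pyranone and to spare the acetate and benzyl ether, so the 5- and 7-hydroxyls emerge free.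

Step 14
Reactants: 21 4-(benzyloxy)-5-(5,7-dihydroxy-3-methoxy-4-oxo-4H-chromen-2-yl)-2-methoxyphenyl acetate
Product: 22 5-(5,7-dihydroxy-3-methoxy-4-oxo-4H-chromen-2-yl)-4-hydroxy-2-methoxyphenyl acetate (5,7,2',5'-tetrahydroxy-3,4'-dimethoxyflavone 5'-acetate)
Conditions: H2 (1 atm), 10% Pd/C, EtOAc–THF, rt
Reagents that add atoms: none
Why: Catalytic hydrogenolysis of the single aryl benzyl ether under neutral, non-alcoholic conditions should leave the aryl acetate, the methyl ethers and the flavone C2=C3 bond untouched.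

**Compound list**
1 | vanillin | COc1cc(C=O)ccc1O | starting material
2 | 3-methoxy-4-(methoxymethoxy)benzaldehyde | COCOc1ccc(C=O)cc1OC | intermediate
3 | 3-methoxy-4-(methoxymethoxy)phenyl formate (not isolated) | COCOc1ccc(OC=O)cc1OC | intermediate
4 | 3-methoxy-4-(methoxymethoxy)phenol | COCOc1ccc(O)cc1OC | intermediate
5 | 4-(benzyloxy)-2-methoxy-1-(methoxymethoxy)benzene | COCOc1ccc(OCc2ccccc2)cc1OC | intermediate
6 | 1-(benzyloxy)-2-bromo-5-methoxy-4-(methoxymethoxy)benzene | COCOc1cc(Br)c(OCc2ccccc2)cc1OC | intermediate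
7 | 2-(benzyloxy)-4-methoxy-5-(methoxymethoxy)benzoic acid | COCOc1cc(C(=O)O)c(OCc2ccccc2)cc1OC | intermediate
8 | methyl p-tolyl sulfoxide (racemic) | Cc1ccc(S(C)=O)cc1 | starting material
9 | methyl methoxyacetate | COCC(=O)OC | starting material
10 | 1-methoxy-3-(4-methylbenzenesulfinyl)propan-2-one (racemic) | COCC(=O)CS(=O)c1ccc(C)cc1 | intermediate
11 | 4-(dimethylamino)-1-methoxy-3-(4-methylbenzenesulfinyl)but-3-en-2-one (racemic, alkene geometry labile) | COCC(=O)C(=CN(C)C)S(=O)c1ccc(C)cc1 | intermediate
12 | 2-(benzyloxy)-4-methoxy-5-(methoxymethoxy)benzoyl chloride (not isolated) | COCOc1cc(C(=O)Cl)c(OCc2ccccc2)cc1OC | intermediate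
13 | 1-[2-(benzyloxy)-4-methoxy-5-(methoxymethoxy)phenyl]-5-(dimethylamino)-2-methoxy-4-(4-methylbenzenesulfinyl)pent-4-ene-1,3-dione (stereoisomer and keto–enol mixture) | COCOc1cc(C(=O)C(OC)C(=O)C(=CN(C)C)S(=O)c2ccc(C)cc2)c(OCc2ccccc2)cc1OC | intermediate
14 | 2-[2-(benzyloxy)-5-hydroxy-4-methoxyphenyl]-3-methoxy-5-(4-methylbenzenesulfinyl)-4H-pyran-4-one (racemic at S) | COc1c(-c2cc(O)c(OC)cc2OCc2ccccc2)occ(S(=O)c2ccc(C)cc2)c1=O | intermediate
15 | 4-(benzyloxy)-2-methoxy-5-[3-methoxy-5-(4-methylbenzenesulfinyl)-4-oxo-4H-pyran-2-yl]phenyl acetate (racemic at S) | COc1c(-c2cc(OC(C)=O)c(OC)cc2OCc2ccccc2)occ(S(=O)c2ccc(C)cc2)c1=O | intermediate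
16 | methyl acetoacetate | COC(=O)CC(C)=O | starting material
17 | methyl 3-(trimethylsilyloxy)but-2-enoate (E/Z mixture) | COC(=O)C=C(C)O[Si](C)(C)C | intermediate
18 | (1Z)-1-methoxy-1,3-bis(trimethylsilyloxy)buta-1,3-diene | CO/C(O[Si](C)(C)C)=C/C(=C)O[Si](C)(C)C | intermediate
19 | 4-(benzyloxy)-5-[3,5-dimethoxy-4a-(4-methylbenzenesulfinyl)-4-oxo-5,7-bis(trimethylsilyloxy)-4a,5,8,8a-tetrahydro-4H-chromen-2-yl]-2-methoxyphenyl acetate (cis ring fusion: sulfinyl at C4a and H at C8a on the same face; racemic, both epimers at C5 and at S; not isolated) | COC1=C(c2cc(OC(C)=O)c(OC)cc2OCc2ccccc2)OC2CC(O[Si](C)(C)C)=CC(OC)(O[Si](C)(C)C)C2(S(=O)c2ccc(C)cc2)C1=O | intermediate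
20 | 4-(benzyloxy)-2-methoxy-5-[3-methoxy-4-oxo-5,7-bis(trimethylsilyloxy)-4H-chromen-2-yl]phenyl acetate (not isolated) | COc1c(-c2cc(OC(C)=O)c(OC)cc2OCc2ccccc2)oc2cc(O[Si](C)(C)C)cc(O[Si](C)(C)C)c2c1=O | intermediate
21 | 4-(benzyloxy)-5-(5,7-dihydroxy-3-methoxy-4-oxo-4H-chromen-2-yl)-2-methoxyphenyl acetate | COc1c(-c2cc(OC(C)=O)c(OC)cc2OCc2ccccc2)oc2cc(O)cc(O)c2c1=O | intermediate
22 | 5,7,2',5'-tetrahydroxy-3,4'-dimethoxyflavone 5'-acetate | COc1cc(O)c(-c2oc3cc(O)cc(O)c3c(=O)c2OC)cc1OC(C)=O | target

**Step count**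
Total: 14 steps. Longest linear sequence: 10 steps (1, 2, 3, 4, 5, 8, 9, 10, 13, 14).

**Steps most likely to fail**

Step 13 (key step). The diene may add only in Michael fashion, after which the C5 carbanion expels the ring oxygen and the pyranone opens. Silyl transfer to the sulfinyl oxygen may divert the reaction to Pummerer-type products. The cycloaddition may also be too slow below the temperature at which the diene degrades. The fallback uses known chemistry (Baker–Venkataraman flavone synthesis), sets out from acid 7 and comes back to the route at target 22. Phloroglucinol and methoxyacetonitrile (Hoesch reaction: ZnCl2, HCl, Et2O, then hot water) should give 1-(2,4,6-trihydroxyphenyl)-2-methoxyethan-1-one F1. BnBr (2 equiv) and K2CO3 in DMF should benzylate the two non-chelated hydroxyls to give 1-[2,4-bis(benzyloxy)-6-hydroxyphenyl]-2-methoxyethan-1-one F2. Esterification of F2 with 7 (EDC, DMAP, CH2Cl2) should give 3,5-bis(benzyloxy)-2-(methoxyacetyl)phenyl 2-(benzyloxy)-4-methoxy-5-(methoxymethoxy)benzoate F3. LiHMDS in THF (−78→0 °C) should bring about the 1,5-acyl shift to 1-[2,4-bis(benzyloxy)-6-hydroxyphenyl]-3-[2-(benzyloxy)-4-methoxy-5-(methoxymethoxy)phenyl]-2-methoxypropane-1,3-dione F4. TsOH in MeOH–CH2Cl2 should cyclodehydrate F4 and remove the MOM group to give 5,7-bis(benzyloxy)-2-[2-(benzyloxy)-5-hydroxy-4-methoxyphenyl]-3-methoxy-4H-chromen-4-one F5. Ac2O and pyridine should then give 4-(benzyloxy)-5-[5,7-bis(benzyloxy)-3-methoxy-4-oxo-4H-chromen-2-yl]-2-methoxyphenyl acetate F6. Hydrogenolysis of all three benzyl ethers (H2, Pd/C, EtOAc–THF) should give 22.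

Step 8. The hindered aroyl chloride may acylate the enolate on oxygen, or proton transfer from the more acidic product may stall conversion. The fallback replaces acylation by aldol addition and oxidation; it sets out from bromide 6 (with 11) and comes back at 13. Bromine–lithium exchange of 6 (n-BuLi, THF, −78 °C) and quenching with DMF should give 2-(benzyloxy)-4-methoxy-5-(methoxymethoxy)benzaldehyde F7. The lithium enolate of 11 (LiHMDS, THF, −78 °C) should add to F7 to give 1-[2-(benzyloxy)-4-methoxy-5-(methoxymethoxy)phenyl]-5-(dimethylamino)-1-hydroxy-2-methoxy-4-(4-methylbenzenesulfinyl)pent-4-en-3-one F8 as a diastereomer mixture. Oxidation of F8 with Dess–Martin periodinane (CH2Cl2, rt), which tolerates sulfoxides, should give 13.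

Step 9. The vinyl sulfoxide may be deoxygenated or degraded under protic acid, methanol may add at the doubly activated C6 and open the ring, or MOM cleavage may be incomplete. The fallback carries sulfur at the sulfide level through the acid step and oxidises afterwards; it sets out from ester 9 and comes back at 15. (p-Tolylthio)methyllithium (methyl p-tolyl sulfide, n-BuLi, DABCO, THF, 0 °C; 2 equiv) and 9 should give 1-methoxy-3-[(4-methylphenyl)sulfanyl]propan-2-one F9. DMF dimethyl acetal should convert F9 into 4-(dimethylamino)-1-methoxy-3-[(4-methylphenyl)sulfanyl]but-3-en-2-one F10. Its lithium enolate and aroyl chloride 12 (as in step 8) should give 1-[2-(benzyloxy)-4-methoxy-5-(methoxymethoxy)phenyl]-5-(dimethylamino)-2-methoxy-4-[(4-methylphenyl)sulfanyl]pent-4-ene-1,3-dione F11. HCl in MeOH, which a sulfide tolerates, should close the ring and remove MOM to give 2-[2-(benzyloxy)-5-hydroxy-4-methoxyphenyl]-3-methoxy-5-[(4-methylphenyl)sulfanyl]-4H-pyran-4-one F12. Ac2O and pyridine should give 4-(benzyloxy)-2-methoxy-5-{3-methoxy-5-[(4-methylphenyl)sulfanyl]-4-oxo-4H-pyran-2-yl}phenyl acetate F13. Oxidation of F13 with mCPBA (1.0 equiv, CH2Cl2, −40 °C) should give 15.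

**Further compounds**
F1 | step 13 | 1-(2,4,6-trihydroxyphenyl)-2-methoxyethan-1-one | COCC(=O)c1c(O)cc(O)cc1O
F2 | step 13 | 1-[2,4-bis(benzyloxy)-6-hydroxyphenyl]-2-methoxyethan-1-one | COCC(=O)c1c(O)cc(OCc2ccccc2)cc1OCc1ccccc1
F3 | step 13 | 3,5-bis(benzyloxy)-2-(methoxyacetyl)phenyl 2-(benzyloxy)-4-methoxy-5-(methoxymethoxy)benzoate | COCOc1cc(C(=O)Oc2cc(OCc3ccccc3)cc(OCc3ccccc3)c2C(=O)COC)c(OCc2ccccc2)cc1OC
F4 | step 13 | 1-[2,4-bis(benzyloxy)-6-hydroxyphenyl]-3-[2-(benzyloxy)-4-methoxy-5-(methoxymethoxy)phenyl]-2-methoxypropane-1,3-dione | COCOc1cc(C(=O)C(OC)C(=O)c2c(O)cc(OCc3ccccc3)cc2OCc2ccccc2)c(OCc2ccccc2)cc1OC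
F5 | step 13 | 5,7-bis(benzyloxy)-2-[2-(benzyloxy)-5-hydroxy-4-methoxyphenyl]-3-methoxy-4H-chromen-4-one | COc1c(-c2cc(O)c(OC)cc2OCc2ccccc2)oc2cc(OCc3ccccc3)cc(OCc3ccccc3)c2c1=O
F6 | step 13 | 4-(benzyloxy)-5-[5,7-bis(benzyloxy)-3-methoxy-4-oxo-4H-chromen-2-yl]-2-methoxyphenyl acetate | COc1c(-c2cc(OC(C)=O)c(OC)cc2OCc2ccccc2)oc2cc(OCc3ccccc3)cc(OCc3ccccc3)c2c1=O
F7 | step 8 | 2-(benzyloxy)-4-methoxy-5-(methoxymethoxy)benzaldehyde | COCOc1cc(C=O)c(OCc2ccccc2)cc1OC
F8 | step 8 | 1-[2-(benzyloxy)-4-methoxy-5-(methoxymethoxy)phenyl]-5-(dimethylamino)-1-hydroxy-2-methoxy-4-(4-methylbenzenesulfinyl)pent-4-en-3-one (diastereomer mixture) | COCOc1cc(C(O)C(OC)C(=O)C(=CN(C)C)S(=O)c2ccc(C)cc2)c(OCc2ccccc2)cc1OC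
F9 | step 9 | 1-methoxy-3-[(4-methylphenyl)sulfanyl]propan-2-one | COCC(=O)CSc1ccc(C)cc1
F10 | step 9 | 4-(dimethylamino)-1-methoxy-3-[(4-methylphenyl)sulfanyl]but-3-en-2-one | COCC(=O)C(=CN(C)C)Sc1ccc(C)cc1
F11 | step 9 | 1-[2-(benzyloxy)-4-methoxy-5-(methoxymethoxy)phenyl]-5-(dimethylamino)-2-methoxy-4-[(4-methylphenyl)sulfanyl]pent-4-ene-1,3-dione | COCOc1cc(C(=O)C(OC)C(=O)C(=CN(C)C)Sc2ccc(C)cc2)c(OCc2ccccc2)cc1OC
F12 | step 9 | 2-[2-(benzyloxy)-5-hydroxy-4-methoxyphenyl]-3-methoxy-5-[(4-methylphenyl)sulfanyl]-4H-pyran-4-one | COc1c(-c2cc(O)c(OC)cc2OCc2ccccc2)occ(Sc2ccc(C)cc2)c1=O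
F13 | step 9 | 4-(benzyloxy)-2-methoxy-5-{3-methoxy-5-[(4-methylphenyl)sulfanyl]-4-oxo-4H-pyran-2-yl}phenyl acetate | COc1c(-c2cc(OC(C)=O)c(OC)cc2OCc2ccccc2)occ(Sc2ccc(C)cc2)c1=O
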